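**Plan**

- Numbering the chain C1=C2–C3(=O)–C4–C5(=O)–C6–C7 from ring A (styryl end) to ring B, the C3 carbonyl lies between alkene carbon C2 and the doubly activated C4 methylene, so it can be delivered as carbon monoxide.
- Retrosynthesis: a CO2tBu group is put back on C4, then C2–C3 and C3–C4 are cut to give a ring A (E)-alkenyl bromide, CO and a ring B β-keto ester. The keto ester is cut at C4–C5 to dihydroferulic acid and Meldrum's acid; the bromide goes back to ferulic acid.
- Forward: each arm is made in two steps, the three components are joined in one palladium-catalysed carbonylation, then the ester carbon leaves as CO2 and both phenols are freed. The chain is acyclic and no ring is formed.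
- Stereochemistry: the E C1=C2 alkene is the only stereo-element. It is fixed by the E-selective bromodecarboxylation and carried through oxidative addition with retention.

Key step: step 5

Assumption: both phenols are carried as tert-butyldimethylsilyl (TBS) ethers, because aryl silyl ethers should withstand the trifluoroacetic acid that unmasks the C4 carboxyl group; any partial loss is harmless since the last step removes them.

**Route**

Step 1
Reactants: 1 ferulic acid
Product: 3 (E)-3-[4-(tert-butyldimethylsilyloxy)-3-methoxyphenyl]prop-2-enoic acid, via bis-silylated ferulic acid 2 (not isolated)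
Conditions: TBSCl (2.5 equiv), imidazole (5 equiv), DMF, rt; then THF/H2O/AcOH added to the flask, rt
Reagents that add atoms: tert-butyldimethylsilyl chloride, CC(C)(C)[Si](C)(C)Cl
Why: Corey silylation of both acidic OH groups followed by selective solvolysis of the much more labile silyl ester in aqueous acetic acid should leave the acid-tolerant aryl silyl ether in place.

Step 2
Reactants: 3 (E)-3-[4-(tert-butyldimethylsilyloxy)-3-methoxyphenyl]prop-2-enoic acid
Product: 4 (E)-[4-(2-bromoethenyl)-2-methoxyphenoxy](tert-butyl)dimethylsilane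
Conditions: NBS (1.05 equiv), Et3N (10 mol%), CH2Cl2, rt, short reaction time, exclusion of light
Reagents that add atoms: N-bromosuccinimide, O=C1CCC(=O)N1Br
Why: In this catalytic Hunsdiecker-type bromodecarboxylation the carboxylate alkene takes up electrophilic bromine to give a benzylic cation stabilised by the para silyloxy group, and loss of CO2 should deliver the (E)-bromoalkene faster than the ring is brominated in CH2Cl2.

Step 3
Reactants: 5 3-(4-hydroxy-3-methoxyphenyl)propanoic acid (dihydroferulic acid)
Product: 7 3-[4-(tert-butyldimethylsilyloxy)-3-methoxyphenyl]propanoic acid, via bis-silylated dihydroferulic acid 6 (not isolated)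
Conditions: TBSCl (2.5 equiv), imidazole (5 equiv), DMF, rt; then THF/H2O/AcOH added to the flask, rt
Reagents that add atoms: tert-butyldimethylsilyl chloride, CC(C)(C)[Si](C)(C)Cl
Why: The same Corey silylation and selective silyl ester solvolysis as in step 1 applies, here on a substrate without the alkene.

Step 4
Reactants: 7 3-[4-(tert-butyldimethylsilyloxy)-3-methoxyphenyl]propanoic acid; 8 Meldrum's acid
Product: 10 tert-butyl 5-[4-(tert-butyldimethylsilyloxy)-3-methoxyphenyl]-3-oxopentanoate, via acyl Meldrum's acid 9 (not isolated)
Conditions: DCC (1.1 equiv), DMAP (1.5 equiv), CH2Cl2, 0 °C to rt; urea filtered off, acid wash, solvent exchange; then t-BuOH (5 equiv), toluene, 90 °C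
Reagents that add atoms: tert-butanol, CC(C)(C)O; Meldrum's acid (reactant 8), CC1(C)OC(=O)CC(=O)O1
Why: Carbodiimide-mediated C-acylation of Meldrum's acid and thermal fragmentation of the adduct to an acylketene (loss of acetone and CO2) that is trapped by tert-butanol is the Oikawa–Yonemitsu β-keto ester synthesis.

Step 5
Reactants: 4 (E)-[4-(2-bromoethenyl)-2-methoxyphenoxy](tert-butyl)dimethylsilane; 10 tert-butyl 5-[4-(tert-butyldimethylsilyloxy)-3-methoxyphenyl]-3-oxopentanoate (1.2 equiv); 11 carbon monoxide
Product: 12 tert-butyl (E)-5-[4-(tert-butyldimethylsilyloxy)-3-methoxyphenyl]-2-{3-[4-(tert-butyldimethylsilyloxy)-3-methoxyphenyl]propanoyl}-3-oxopent-4-enoate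
Conditions: Pd(dba)2 (5 mol%), Xantphos (5 mol%), MgCl2 (2 equiv), Et3N (3 equiv), CO (1 atm), 1,4-dioxane, 80 °C; aqueous citric acid work-up
Reagents that add atoms: carbon monoxide (reactant 11), [C-]#[O+]
Why: Proposed new method: zerovalent palladium carrying Xantphos should insert into the alkenyl C–Br bond of 4 with retention of the E geometry, CO insertion then gives a cinnamoyl complex of divalent palladium, and the magnesium-chelated enolate of 10 (soft enolisation by MgCl2 and Et3N) is acylated at carbon, which releases zerovalent palladium and forms C2–C3 and C3–C4 in one operation. The closest known reaction type is the palladium-catalysed carbonylative C-acylation of 1,3-dicarbonyl compounds with aryl bromides under MgCl2 and Et3N, together with the long-established alkoxycarbonylation of alkenyl bromides, so only the pairing of an alkenyl acylpalladium species with a dicarbonyl carbon nucleophile is untested. No ring closes and no stereocentre is set, because the new methine carbon is flanked by three carbonyl groups and is fully enolised. The step needs acylation at carbon and not oxygen, reaction at C4 only, CO insertion ahead of direct vinylation, and survival of the E alkene: magnesium chelation steers the acyl group to carbon, only the methylene between ketone and ester is acidic enough for MgCl2 and Et3N, the wide bite angle of Xantphos favours the acyl complex under 1 atm of CO, and oxidative addition is stereoretentive. The product is a stronger acid than 10 and stays as its magnesium chelate until work-up, which should shield the new enone from conjugate addition by unreacted enolate.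

Step 6
Reactants: 12 tert-butyl triketo ester
Product: 14 (E)-1,7-bis[4-(tert-butyldimethylsilyloxy)-3-methoxyphenyl]hept-1-ene-3,5-dione, via triketo acid 13 (not isolated)
Conditions: TFA/CH2Cl2 (1:4), 0 °C to rt; evaporation with toluene, then toluene, 50 °C
Reagents that add atoms: none
Why: Acidolysis of the tert-butyl ester with loss of isobutene unmasks a 2,2-diacylacetic acid, which should decarboxylate through the usual six-membered hydrogen-bonded transition state on gentle warming, while aryl silyl ethers tolerate TFA in CH2Cl2.

Step 7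
Reactants: 14 (E)-1,7-bis[4-(tert-butyldimethylsilyloxy)-3-methoxyphenyl]hept-1-ene-3,5-dione
Product: 15 dihydrocurcumin, (E)-1,7-bis(4-hydroxy-3-methoxyphenyl)hept-1-ene-3,5-dione
Conditions: TBAF (2.4 equiv), AcOH (2.6 equiv), THF, 0 °C
Reagents that add atoms: none
Why: Fluoride-induced cleavage of the two aryl Si–O bonds, buffered with acetic acid so that the phenoxides and the diketone enolate are protonated at once, should free the phenols without exposing the base-sensitive enone–diketone to basic conditions.

**Compound list**

1 | ferulic acid, (E)-3-(4-hydroxy-3-methoxyphenyl)prop-2-enoic acid | COc1cc(/C=C/C(=O)O)ccc1O | starting material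
2 | tert-butyldimethylsilyl (E)-3-[4-(tert-butyldimethylsilyloxy)-3-methoxyphenyl]prop-2-enoate (bis-silylated ferulic acid) | COc1cc(/C=C/C(=O)O[Si](C)(C)C(C)(C)C)ccc1O[Si](C)(C)C(C)(C)C | intermediate
3 | (E)-3-[4-(tert-butyldimethylsilyloxy)-3-methoxyphenyl]prop-2-enoic acid | COc1cc(/C=C/C(=O)O)ccc1O[Si](C)(C)C(C)(C)C | intermediate
4 | (E)-[4-(2-bromoethenyl)-2-methoxyphenoxy](tert-butyl)dimethylsilane | COc1cc(/C=C/Br)ccc1O[Si](C)(C)C(C)(C)C | intermediate
5 | 3-(4-hydroxy-3-methoxyphenyl)propanoic acid (dihydroferulic acid) | COc1cc(CCC(=O)O)ccc1O | starting material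
6 | tert-butyldimethylsilyl 3-[4-(tert-butyldimethylsilyloxy)-3-methoxyphenyl]propanoate (bis-silylated dihydroferulic acid) | COc1cc(CCC(=O)O[Si](C)(C)C(C)(C)C)ccc1O[Si](C)(C)C(C)(C)C | intermediate
7 | 3-[4-(tert-butyldimethylsilyloxy)-3-methoxyphenyl]propanoic acid | COc1cc(CCC(=O)O)ccc1O[Si](C)(C)C(C)(C)C | intermediate
8 | Meldrum's acid, 2,2-dimethyl-1,3-dioxane-4,6-dione | CC1(C)OC(=O)CC(=O)O1 | starting material
9 | 5-{3-[4-(tert-butyldimethylsilyloxy)-3-methoxyphenyl]-1-hydroxypropylidene}-2,2-dimethyl-1,3-dioxane-4,6-dione (acyl Meldrum's acid, enol form) | COc1cc(CCC(O)=C2C(=O)OC(C)(C)OC2=O)ccc1O[Si](C)(C)C(C)(C)C | intermediate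
10 | tert-butyl 5-[4-(tert-butyldimethylsilyloxy)-3-methoxyphenyl]-3-oxopentanoate | COc1cc(CCC(=O)CC(=O)OC(C)(C)C)ccc1O[Si](C)(C)C(C)(C)C | intermediate
11 | carbon monoxide | [C-]#[O+] | starting material
12 | tert-butyl (E)-5-[4-(tert-butyldimethylsilyloxy)-3-methoxyphenyl]-2-{3-[4-(tert-butyldimethylsilyloxy)-3-methoxyphenyl]propanoyl}-3-oxopent-4-enoate (drawn as the triketo tautomer; the central carbon is enolised and carries no defined configuration) | COc1cc(/C=C/C(=O)C(C(=O)OC(C)(C)C)C(=O)CCc2ccc(O[Si](C)(C)C(C)(C)C)c(OC)c2)ccc1O[Si](C)(C)C(C)(C)C | intermediate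
13 | (E)-5-[4-(tert-butyldimethylsilyloxy)-3-methoxyphenyl]-2-{3-[4-(tert-butyldimethylsilyloxy)-3-methoxyphenyl]propanoyl}-3-oxopent-4-enoic acid (triketo acid) | COc1cc(/C=C/C(=O)C(C(=O)O)C(=O)CCc2ccc(O[Si](C)(C)C(C)(C)C)c(OC)c2)ccc1O[Si](C)(C)C(C)(C)C | intermediate
14 | (E)-1,7-bis[4-(tert-butyldimethylsilyloxy)-3-methoxyphenyl]hept-1-ene-3,5-dione | COc1cc(/C=C/C(=O)CC(=O)CCc2ccc(O[Si](C)(C)C(C)(C)C)c(OC)c2)ccc1O[Si](C)(C)C(C)(C)C | intermediate
15 | dihydrocurcumin, (E)-1,7-bis(4-hydroxy-3-methoxyphenyl)hept-1-ene-3,5-dione | COc1cc(/C=C/C(=O)CC(=O)CCc2ccc(O)c(OC)c2)ccc1O | target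

**Step count**

Total: 7 steps. Longest linear sequence: 5 steps (steps 1, 2, 5, 6, 7 or steps 3, 4, 5, 6, 7).

**Steps most likely to fail**

1. Step 5 (carbonylative C-acylation). What may go wrong:
 - direct, CO-free vinylation of the enolate;
 - acylation at oxygen;
 - conjugate addition of unreacted enolate to the enone as it forms;
 - stalling of the catalyst through chelation of palladium by the triketone product.

 The fallback uses known chemistry, sets out from 3 and 10 and comes back to the route at 12. Acid 3 is treated with (COCl)2 and catalytic DMF in CH2Cl2 to give (E)-3-[4-(tert-butyldimethylsilyloxy)-3-methoxyphenyl]prop-2-enoyl chloride F1. F1 acylates the magnesium enolate of 10 at carbon (MgCl2, pyridine, CH2Cl2, 0 °C to rt), the classical magnesium-mediated C-acylation of β-keto esters, to give 12. The C3 carbonyl then stems from ferulic acid and not from CO, and steps 6 and 7 follow unchanged.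

2. Step 6 (ester cleavage and decarboxylation). What may go wrong:
 - acid-induced loss of one acyl arm by retro-Claisen cleavage of the triacylmethane;
 - acid-catalysed closure of the enol oxygen onto the enone (six-membered oxa-Michael ring formation);
 - uneven loss of the silyl ethers.

 The fallback sets out from 9 and comes back at 15, replacing acid by fluoride for the unmasking. Acyl Meldrum's acid 9 is heated with 2-(trimethylsilyl)ethanol in place of tert-butanol to give 2-(trimethylsilyl)ethyl 5-[4-(tert-butyldimethylsilyloxy)-3-methoxyphenyl]-3-oxopentanoate F2. F2 is joined with 4 and 11 under the conditions of step 5 to give 2-(trimethylsilyl)ethyl (E)-5-[4-(tert-butyldimethylsilyloxy)-3-methoxyphenyl]-2-{3-[4-(tert-butyldimethylsilyloxy)-3-methoxyphenyl]propanoyl}-3-oxopent-4-enoate F3. Excess TBAF in THF should cleave the silylethyl ester by fluoride-triggered fragmentation together with both aryl silyl ethers. Buffering with AcOH gives (E)-5-(4-hydroxy-3-methoxyphenyl)-2-[3-(4-hydroxy-3-methoxyphenyl)propanoyl]-3-oxopent-4-enoic acid F4, which should lose CO2 on standing to give 15 directly, so that no strong acid is used.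

3. Step 2 (bromodecarboxylation). What may go wrong:
 - electrophilic bromination of the electron-rich ring;
 - addition of bromine to the product alkene;
 - erosion of the E geometry.

 The fallback sets out from 3 and comes back at 4, with no electrophilic bromine source. Ozonolysis of 3 (O3, CH2Cl2/MeOH, −78 °C; Me2S) cuts the acrylic acid down to 4-(tert-butyldimethylsilyloxy)-3-methoxybenzaldehyde F5, the silyl ether of vanillin, which could equally be made from vanillin and TBSCl. Takai–Utimoto bromo-olefination of F5 (CHBr3, CrBr2 generated from CrBr3 and LiAlH4, THF, 0 °C to rt) should then give 4 with E selectivity.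

**Further compounds**

F1 | step 5 | (E)-3-[4-(tert-butyldimethylsilyloxy)-3-methoxyphenyl]prop-2-enoyl chloride | COc1cc(/C=C/C(=O)Cl)ccc1O[Si](C)(C)C(C)(C)C
F2 | step 6 | 2-(trimethylsilyl)ethyl 5-[4-(tert-butyldimethylsilyloxy)-3-methoxyphenyl]-3-oxopentanoate | COc1cc(CCC(=O)CC(=O)OCC[Si](C)(C)C)ccc1O[Si](C)(C)C(C)(C)C
F3 | step 6 | 2-(trimethylsilyl)ethyl (E)-5-[4-(tert-butyldimethylsilyloxy)-3-methoxyphenyl]-2-{3-[4-(tert-butyldimethylsilyloxy)-3-methoxyphenyl]propanoyl}-3-oxopent-4-enoate | COc1cc(/C=C/C(=O)C(C(=O)OCC[Si](C)(C)C)C(=O)CCc2ccc(O[Si](C)(C)C(C)(C)C)c(OC)c2)ccc1O[Si](C)(C)C(C)(C)C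
F4 | step 6 | (E)-5-(4-hydroxy-3-methoxyphenyl)-2-[3-(4-hydroxy-3-methoxyphenyl)propanoyl]-3-oxopent-4-enoic acid | COc1cc(/C=C/C(=O)C(C(=O)O)C(=O)CCc2ccc(O)c(OC)c2)ccc1O
F5 | step 2 | 4-(tert-butyldimethylsilyloxy)-3-methoxybenzaldehyde | COc1cc(C=O)ccc1O[Si](C)(C)C(C)(C)C
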